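**Retrosynthetic overview**
1. Target 6 ⇒ allylic hydroperoxide 5: the oxirane is the only ring made, and it is made last, by titanium-templated transfer of the peroxy oxygen to C2=C3 syn to the 1β-oxygen.
2. 5 ⇒ enone hydrazone 3: the key C1–O bond comes from photosensitised singlet O2 at C1, and loss of N2 moves the alkene to C2=C3 (photooxygenative Wharton-type transposition).
3. 3 ⇒ enone 2 + hydrazine; 2 ⇒ gibberellic acid 1 by allylic oxidation.
4. Rings A–D, the 19,10-lactone and C4, C5, C6, C8, C9, C10, C13 are bought with 1; C1, C2 and C3 are set by the substrate (β-face attack opposite the lactone bridge, then syn delivery).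

Assumption: gibberellic acid, a bulk fermentation product, counts as the cheap commercial chiral starting material; β is the ring A face of the C4 methyl and of the 3-OH of gibberellic acid, α is the face of the 19,10-lactone bridge; compound 6 is the gibberellin named in the task and is called the target gibberellin below.

**Step 1**
Reactants: 1 gibberellic acid
Product: 2 3-dehydrogibberellic acid (3-oxo-1-ene)
Conditions: activated MnO2 (25 equiv), acetone, 23 °C, 8 h, dark; Celite filtration
Reagents that add atoms: none
Why: Allylic alcohol oxidation with MnO2 dehydrogenates only the secondary allylic 3-OH (tertiary 13-OH, acid, lactone and 16-methylene are untouched) under neutral conditions that avoid lactone migration and retro-Claisen opening; C3 is deliberately erased and no new stereocentre forms.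

**Step 2**
Reactants: 2 3-dehydrogibberellic acid
Product: 3 3-dehydrogibberellic acid (E)-hydrazone
Conditions: N2H4·H2O (1.15 equiv), 4 Å MS, THF, −10 → 0 °C, 3 h, Ar, dark; filter, strip cold with toluene, use at once
Reagents that add atoms: hydrazine, SMILES NN
Why: Hydrazone condensation (first stage of a Wharton protocol), buffered by the substrate's own 7-CO2H, is driven by water removal while aza-Michael addition at hindered C1 is reversible; NH2 settles anti to quaternary C4 (E), pyrazoline closure would need a bridgehead C=N and is geometrically barred, and no stereocentre is touched.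

**Step 3**
Reactants: 3 3-dehydrogibberellic acid (E)-hydrazone
Product: 5 1β-hydroperoxy-2-ene acid, via hydroperoxy alkenyl diazene 4 (not isolated)
Conditions: O2, tetraphenylporphyrin (0.5 mol %), white LEDs, CH2Cl2/MeOH 9:1, −78 °C, stop when 3 is consumed; Ar sparge 20 min at −78 °C, then −78 → 0 °C, 1 h; SiO2 plug
Reagents that add atoms: dioxygen, SMILES O=O
Why: Proposed new method: a vinylogous aza-ene (Schenck-type) photooxygenation merged with a Wharton-type diazene fragmentation. The N-amino-1-azadiene H2N–N=C3–C2=C1 is far more electron-rich than the isolated 16-methylene, so singlet O2 should react only in ring A. It should bond at the nucleophilic terminal carbon C1, because C3 is fully substituted next to quaternary C4 and a [4+2] mode is excluded by the locked s-trans azadiene. Attack from the β face, opposite the lactone bridge, sets C1 as 1β. N-to-O proton relay through methanol then gives alkenyl diazene 4, the species a Wharton reaction generates, which on warming under argon expels N2 and leaves H on C3 with the alkene at C2=C3. The closest known reactions are the Schenck ene reaction of alkenes, the hydroperoxidation of simple hydrazones at the azomethine carbon to α-azo hydroperoxides, and the Wharton transposition.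

**Step 4**
Reactants: 5 1β-hydroperoxy-2-ene acid
Product: 6 target gibberellin (2β,3β-epoxy-1β,13-dihydroxy-16-ene 19,10-lactone 7-acid)
Conditions: Ti(OiPr)4 (2.0 equiv), 4 Å MS, CH2Cl2/THF 5:1, −20 → 0 °C, 6 h; 10% aq. tartaric acid work-up
Reagents that add atoms: none
Why: Epoxy-hydroxylation of an allylic hydroperoxide: on the tetravalent titanium alkoxide template (the first equivalent is taken up by the 7-CO2H) the peroxy oxygen is passed to C2=C3 of a titanium-bound 1β-alkoxide from the face of the C1–O bond, as in hydroxyl-directed Ti(OiPr)4/ROOH epoxidation of cyclohexenols, which sets C2 and C3 as the 2β,3β-oxirane cis to 1β-OH; the hindered tertiary 13-OH is a poor director, so the 16-methylene should survive.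

**Compound list**
1 | gibberellic acid (3β,13-dihydroxy-1,16-diene 19,10-lactone 7-acid) | C=C1C[C@]23C[C@@]1(O)CC[C@H]2[C@@]12OC(=O)[C@@](C)([C@H]1[C@@H]3C(=O)O)[C@@H](O)C=C2 | starting material
2 | 3-dehydrogibberellic acid (3-oxo-1-ene) | C=C1C[C@]23C[C@@]1(O)CC[C@H]2[C@@]12OC(=O)[C@@](C)([C@H]1[C@@H]3C(=O)O)C(=O)C=C2 | intermediate
3 | 3-dehydrogibberellic acid (E)-hydrazone | C=C1C[C@]23C[C@@]1(O)CC[C@H]2[C@@]12OC(=O)[C@@](C)([C@H]1[C@@H]3C(=O)O)/C(=N/N)C=C2 | intermediate
4 | hydroperoxy alkenyl diazene (1β-hydroperoxy-3-diazenyl-2-ene) | C=C1C[C@]23C[C@@]1(O)CC[C@H]2[C@@]12OC(=O)[C@@](C)([C@H]1[C@@H]3C(=O)O)C(N=N)=C[C@H]2OO | intermediate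
5 | 1β-hydroperoxy-2-ene acid (1β-hydroperoxy-13-hydroxy-2,16-diene 19,10-lactone 7-acid) | C=C1C[C@]23C[C@@]1(O)CC[C@H]2[C@@]12OC(=O)[C@@](C)([C@H]1[C@@H]3C(=O)O)C=C[C@H]2OO | intermediate
6 | target gibberellin (2β,3β-epoxy-1β,13-dihydroxy-16-ene 19,10-lactone 7-acid) | C=C1C[C@]23C[C@@]1(O)CC[C@H]2[C@@]12OC(=O)[C@@](C)([C@H]1[C@@H]3C(=O)O)[C@H]1O[C@H]1[C@H]2O | target

**Totals**
Total steps: 4. Longest linear sequence: 4.

**Three steps most likely to fail**

Step 3 (the new photooxygenative transposition). It can fail through O2 attack at C3 or at nitrogen, through dioxetane cleavage of C1–C2, or through oxidation of the diazene by the new hydroperoxide. The fallback uses known chemistry, sets out from 2 and comes back to the route at 6. Weitz–Scheffer epoxidation of 2 (30% H2O2, NaHCO3, MeOH/THF, 0 °C) gives, by β-face attack at C1, the 1β,2β-epoxy-3-ketone F1. Wharton transposition of it (N2H4·H2O, cat. AcOH, MeOH, 0 → 23 °C) gives the allylic alcohol 1β-hydroxy-2-ene acid F2. Hydroxyl-directed epoxidation of that alcohol (VO(acac)2 5 mol %, t-BuOOH 1.05 equiv, CH2Cl2/THF, 0 °C) gives 6.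

Step 2 (making and handling hydrazone 3). The donor push of the N-amino azadiene is aligned with the axial allylic C10–O bond, so the lactone may ionise (a vinylogous Wharton-type loss of the carboxylate). Azine formation and hydrazinolysis of the lactone are further risks. The fallback sets out from 2 and comes back at 3. Silyl-transfer hydrazonation with 1,2-bis(tert-butyldimethylsilyl)hydrazine (2.2 equiv) and Sc(OTf)3 (1 mol %) in CH2Cl2 at 0 °C uses no free hydrazine and no protic acid, and silylates the acid as well. It gives the storable N-silyl hydrazone silyl ester F3. TBAF/AcOH in THF at −40 °C strips both silyl groups to release 3 just before irradiation.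

Step 4 (titanium-mediated oxygen transfer on the free acid). The carboxylic acid may tie up the titanium even with the second equivalent, the Lewis acid may dehydrate the hydroperoxide to the 1-oxo-2-ene, or a 13-O–Ti species may epoxidise the 16-methylene. The fallback sets out from 5 and comes back at 6. The O–O bond is reduced first (PPh3, CH2Cl2/THF, 0 °C) to the allylic alcohol 1β-hydroxy-2-ene acid F4 (same structure as F2). The oxirane is then installed with an external oxidant under a catalyst that tolerates carboxylic acids (VO(acac)2 5 mol %, t-BuOOH 1.05 equiv, 0 °C).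

**Further compounds**
F1 | step 3 | 1β,2β-epoxy-3-oxo-13-hydroxy-16-ene 19,10-lactone 7-acid | C=C1C[C@]23C[C@@]1(O)CC[C@H]2[C@@]12OC(=O)[C@@](C)([C@H]1[C@@H]3C(=O)O)C(=O)[C@H]1O[C@H]12
F2 | step 3 | 1β-hydroxy-2-ene acid (1β,13-dihydroxy-2,16-diene 19,10-lactone 7-acid) | C=C1C[C@]23C[C@@]1(O)CC[C@H]2[C@@]12OC(=O)[C@@](C)([C@H]1[C@@H]3C(=O)O)C=C[C@H]2O
F3 | step 2 | 3-dehydrogibberellic acid (E)-N-(tert-butyldimethylsilyl)hydrazone tert-butyldimethylsilyl ester | C=C1C[C@]23C[C@@]1(O)CC[C@H]2[C@@]12OC(=O)[C@@](C)([C@H]1[C@@H]3C(=O)O[Si](C)(C)C(C)(C)C)/C(=N/N[Si](C)(C)C(C)(C)C)C=C2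
F4 | step 4 | 1β-hydroxy-2-ene acid (same structure as F2) | C=C1C[C@]23C[C@@]1(O)CC[C@H]2[C@@]12OC(=O)[C@@](C)([C@H]1[C@@H]3C(=O)O)C=C[C@H]2O
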